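The earlier runs and the new flask were computed with made-up constants; the scatter is artificial.

You cannot draw the theta run with one constant rate: G gains 0.8% of the J charged by 5.00 h, then 7.1 percentage points between 6.00 h and 10.0 h. That is the look of autocatalysis, with an induction period.

| flask | J | E | remark | time |
|---|---|---|---|---|
| theta | 13 mM | 9.5 mM | run made earlier |  |
| beta | 33 mM | 9.5 mM | run made earlier |  |
| dawn | 10 mM | 9.50 mM |  | 20 h |
| noon | 15 mM | 9.50 mM |  | 20 h |
| spring | 25 mM | 9.50 mM |  | 20 h |

| run | time / h | G / % | J / % |
|---|---|---|---|
| theta | 1.50 | 0 | 100.0 |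
| theta | 3.00 | 0.4 | 99.8 |
| theta | 5.00 | 0.8 | 99.2 |
| theta | 6.00 | 1.6 | 97.8 |
| theta | 8.00 | 3.8 | 96.2 |
| theta | 10.0 | 8.7 | 89.6 |
| beta | 1.50 | 0.2 | 99.7 |
| beta | 3.00 | 1.8 | 98.7 |
| beta | 5.00 | 10.1 | 90.0 |
| beta | 6.00 | 15.8 | 82.1 |
| beta | 8.00 | 21.1 | 73.4 |
| beta | 10.0 | 18.5 | 71.6 |

(standard deviation of a reading: 0.3 percentage points)

1. [G] at the end for dawn, noon, spring, in this order
2. how that number moves from the first to the last of them (rises, then falls / hardly changes / falls all the way / rises all the way / falls, then rises)

- the numbers in the tables scatter with a standard deviation of 0.3 percentage points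
- "hardly changes" means that all values lie within two and a half points (for a concentration: within two and a half percent of the largest)

In beta the J lost reaches 9.37 mM against 9.5 mM of E charged. So I read the two as used one to one, with E as the limiting reagent.

Now freeze what hardly moves. In theta from 6.00 h to 10.0 h, J stays at 89.6% or above, so c_J and c_E are nearly constant and G grows as a plain exponential. With E charged at 9.5 mM, I take its rate as proportional to c_J and call the factor a, the growth constant per mM of J:

a = 0.0326 /mM/h

Running that line back to zero time gives the seed s, as a share of the J charged: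

s = 0.126%

Beta, read from 3.00 h to 5.00 h, gives a seed of 0.135%. Its a is 0.0261 /mM/h, lower than theta's. But beta has lost 3.30 mM of J by then, so E is no longer frozen, and I keep theta's a.

So you can draw each curve. It starts flat at s·c_J and doubles every ln(2)/(a·c_J). Its knee t_k comes where the frozen line reaches half of c_E:

t_k = ln(half of c_E / (s·c_J)) / (a·c_J)

dawn: 18.2 h

noon: 11.3 h

spring: 6.16 h

Past the knee, J loss runs towards the level c_E. In beta, with J loss near that level, G sinks from 21.1% to 18.5%. Dawn ends 1.79 h past its knee, about one doubling of 2.13 h. Noon ends 8.69 h past and spring 13.8 h past. So I commit to a hump, with noon on top.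

The forecast gives 2 mM, 3.5 mM and 2.9 mM, and says “G rises, then falls across the series”.

The flask gives 3.14 mM, 4.45 mM and 3.14 mM: rises, then falls.

    J + E → G + L (k = 0.0510 /M/h)
    G → X (k = 0.0906 /h)
    J + E + L → G + 2 L (k = 3960 /M²/h)

The knee for dawn was reckoned at 18.2 h, but dawn still holds 49.9% of its E at 20.0 h, so the flask reaches that point about 1.79 h later, and at that time G is still made 1.66 times faster than it is used up, each step taken net. Spring ends 13.8 h past its knee, longer than the half-life of G going to X, 7.65 h, and at 20.0 h it holds 0.0423% of its E, with G at 12.6% of the J charged.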